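## The problem

Sideroxylonal C (20) is a 2-arylchromane made of two diformylphloroglucinol rings: ring A is fused to the pyran ring (O1, C2, C3, C4, C4a, C8a) and ring B is attached at C2. The pyran ring carries three contiguous stereocentres, all trans and (2R,3R,4R): C2 (ring B), C3 (isopropyl) and C4 (isobutyl). C4 is a benzylic carbon that cannot be corrected later, so it has to be set absolutely, and its neighbour C3 is best fixed in the same event. C2 is an O,C-benzylic carbon that ionises easily, so it can be made last and placed under the control of C3. Four aldehydes and five chelated phenols tolerate neither organometallic reagents nor strong base, so the formyl groups should arrive late and the phenols be freed in the last step. The phloroglucinol ethers that stand in for them are very electron-rich, so every acid-promoted step must reckon with ionisation at C2 and loss of the C3 proton. The enabling feature is the C3–C4 pair: two adjacent methines bearing isopropyl (C3) and ring A (C4), with isobutyl on C4 and a one-carbon link (C2) on C3. This is the pattern left when isopropyl and an aryl group add anti across an (E)-alkene carrying isobutyl at one end and boron at the other, the boron later being exchanged for C2 with retention.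

## Retrosynthesis

**20 ⇒ 19 (five O–CH3 bonds).** The phenols are masked as methyl ethers. In 19 each methoxy group lies ortho to a formyl group, so chelation-directed cleavage with BCl3 can remove all five without harsher reagents. Benzyl ethers would not survive the Lewis acids used earlier, and silyl ethers would not survive the organolithium steps.

**19 ⇒ 18 (four C–CHO bonds at C6, C8, C3′, C5′).** The four free ring positions of 18 are the only unsubstituted aromatic carbons, and each is flanked by two oxygen substituents, so no regiochemical question arises. Cutting here rather than carrying aldehydes forward keeps all earlier organometallic chemistry free of carbonyl groups. The forward step must place two formyl groups on each ring without ionising O1–C2 irreversibly.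

**18 ⇒ 16 + 17 (C2–C1′).** Ring B is added as the nucleophile 1,3,5-trimethoxybenzene (17) to the oxocarbenium ion from cyclic acetal 16. Bringing the aryl group in as the nucleophile places it anti to the C3 isopropyl group, which is the 2,3-trans relationship of the target. The opposite polarity (aryl already on C2, hydride delivered to a 2-aryl oxocarbenium ion) would put hydrogen anti to isopropyl and give the 2,3-cis isomer. Compound 17 is symmetric and commercial.

**16 ⇒ 15 (O1–C2).** The cyclic methyl acetal is the aldehyde 15 closed onto the ring A phenol. The MOM group on that oxygen is the only acetal in 15, so a single acid treatment in methanol removes it and closes the ring. This differentiation of one of three ring A oxygens must be built in from the start.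

**15 ⇒ 13 (C2–C3).** The formyl carbon replaces boron: addition of LiCHCl2 to boronate 13, 1,2-shift of C3 with retention, then oxidation. A carbenoid already carrying ring B would be more convergent but would have to combine a hindered secondary boronate with a hindered, electron-rich benzylic carbenoid. The one-carbon reagent is the smallest possible partner.

**13 ⇒ 5 + 11 + 10, through ate complex 12 (C3–isopropyl and C4–C4a).** This is the key cut. Both stereocentres come from one catalytic three-component coupling of alkenylboronate 5, isopropyllithium (11) and aryl triflate 10. A stepwise construction would need two separate asymmetric operations. The boron carries the diol 2 rather than pinacol, because β-substituted alkenyl ate complexes of pinacol esters tend to transfer the alkenyl group directly to palladium, whereas the hindered diol 2 favours the metallate shift. The forward reaction needs a secondary alkyl group to migrate and a di-ortho-substituted triflate to couple.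

**5 ⇒ 3 + 2; 2 ⇒ 1; 10 ⇒ 9 ⇒ 7 ⇒ 6.** Hydroboration of 4-methylpent-1-yne (3) fixes the (E)-geometry on which the relative configuration depends, and diol 2 is one step from acenaphthoquinone (1). Triflate 10 comes from 2-hydroxy-4,6-dimethoxybenzaldehyde (6): MOM protection (7), Dakin-type oxidation through formate 8 to phenol 9, and triflation. The formyl group of 6 is used only to mark the carbon that becomes C4a, so the substitution pattern is unambiguous.

## Roads not taken

**Alternative 1:** The cut is O1–C8a. The precursor is the open-chain C2 carbinol A2, in which both rings already carry their formyl and methoxy groups. In the forward step K2CO3 in DMF generates the C2 alkoxide, which adds to the ortho carbon of the C4 aryl ring (activated by one ortho and one para formyl group) and expels methoxide, closing the pyran ring by addition–elimination. The product A1 is the pentamethyl ether, identical with 19.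
- Merits: the formyl groups serve as activators, no late electrophilic substitution is needed, and only the demethylation remains. In this respect it is better than the chosen plan, whose step 10 must install four formyl groups at once on an acid-sensitive chromane.
- Weak points: A2 is an acyclic array of three contiguous stereocentres between two hexasubstituted rings. Its four aldehydes would have to be masked through every C–C bond formation and unmasked before closure. The ring under attack carries two further methoxy donors, and the nucleophile is a hindered secondary alkoxide. C2 would have to be made as a free-standing carbinol centre rather than induced from C3.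
- Comparison: the chosen plan sets against the cleaner end of Alternative 1 a short, catalytic construction of C3 and C4 and a C2 centre induced by C3.

**Alternative 2:** The cuts are O1–C2 and C2–C3. The precursors are aryl silyl ether A4 (one stereocentre, C4) and 2,4,6-trimethoxybenzaldehyde A5. With SnCl4 the two form an O1–C2 oxocarbenium ion, the trisubstituted alkene attacks through C3, and the exocyclic tertiary cation is trapped as the chloride A3. One C–Cl reduction would then give 18.
- Merits: the ring and two stereocentres (C2, C3) form in one step from a precursor with a single stereocentre, and the route to 18 could be shorter than the chosen one.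
- Weak points: an aryl silyl ether is a poor oxygen donor, and A5 gives a strongly stabilised, weakly electrophilic cation, so C-alkylation of ring A at C6 or C8 may outrun the oxygen pathway. C2 and C3 are set relative to C4 only by chair preferences, which the peri interaction between the C4 isobutyl group and the C5 methoxy group makes hard to predict. The tertiary cation can eliminate, and a dehalogenation step is added.
- Comparison: the chosen plan is longer to 18 but fixes the C3/C4 relationship by a stereospecific mechanism rather than by a conformational preference.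

**Alternative 3:** The cuts are O1–C8a and C4a–C4. The precursors are hydroxy-enoate A7 (C2 and C3 already set) and silyl triflate A8. CsF releases the aryne from A8; the potassium alkoxide of A7 adds at the aryne carbon remote from the flanking methoxy group, and the resulting aryl anion adds to the enoate β-carbon, closing the pyran ring to A6.
- Merits: two bonds and the ring form in one flask without a transition metal. Ring B is in place from the start, so no arylation at C2 is needed. In that respect it is better than the chosen plan, which must rely on facial selectivity in step 9.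
- Weak points: the hindered secondary alkoxide must add to the aryne faster than the aryl anion is protonated. C4 is set only by substrate control in the Michael closure. A7 needs two stereocentres from separate earlier chemistry. A6 carries CH2CO2Me where isobutyl is needed, costing about three further steps (double methyl addition and deoxygenation) to reach 18.
- Comparison: the chosen plan installs isobutyl and isopropyl as such and sets C3/C4 together, so it needs no side-chain correction.

Key step: step 6

Remarks on the chemistry:
- B(mac) denotes the cyclic boronic ester of diol 2.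
- The MandyPhos antipode is chosen so that palladium binds the alkene face leading to (3R,4R)-13. The sense of induction is assumed to follow that of simpler β-alkyl alkenyl ate complexes and would be confirmed on 13.
- Compounds 14 and 16 are formed as mixtures at one centre (C1 of 14, C2 of 16) that is destroyed in the following operation.

## Route

Step 1
Reactants: 1 acenaphthylene-1,2-dione (acenaphthoquinone)
Product: 2 (1R,2S)-1,2-dimethyl-1,2-dihydroacenaphthylene-1,2-diol (cis, meso)
Conditions: AlMe3 (excess), toluene, 0 °C to rt; aq. HCl
Reagents that add atoms: trimethylaluminium, C[Al](C)C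
Why: Double 1,2-addition of methyl to the 1,2-diketone; the second methyl is expected to enter anti to the aluminium alkoxide already in place, giving the cis diol, the only isomer that can span boron in a five-membered ring.

Step 2
Reactants: 3 4-methylpent-1-yne; 2 (1R,2S)-1,2-dimethyl-1,2-dihydroacenaphthylene-1,2-diol
Product: 5 (E)-4-methylpent-1-enylboronic acid B(mac) ester, via alkenyl catechol boronate 4 (not isolated)
Conditions: catecholborane, neat, 70 °C; then 2, THF, rt to 50 °C
Reagents that add atoms: catecholborane, B1Oc2ccccc2O1
Why: Syn hydroboration of the terminal alkyne places boron at the terminus and gives the (E)-alkenyl catechol boronate; transesterification then exchanges the aryl ester for the more stable ester of the ditertiary diol 2 and releases catechol.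

Step 3
Reactants: 6 2-hydroxy-4,6-dimethoxybenzaldehyde
Product: 7 2,4-dimethoxy-6-(methoxymethoxy)benzaldehyde
Conditions: MOMCl, iPr2NEt, CH2Cl2, 0 °C to rt
Reagents that add atoms: chloromethyl methyl ether, COCCl
Why: O-Alkylation of the phenol (MOM protection); the acetal marks the one oxygen that becomes O1 and can later be removed by acid without touching the methyl ethers.

Step 4
Reactants: 7 2,4-dimethoxy-6-(methoxymethoxy)benzaldehyde
Product: 9 2,4-dimethoxy-6-(methoxymethoxy)phenol, via aryl formate 8 (not isolated)
Conditions: mCPBA, CH2Cl2, 0 °C to rt; then K2CO3 (cat.), MeOH, rt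
Reagents that add atoms: 3-chloroperoxybenzoic acid, O=C(OO)c1cccc(Cl)c1
Why: Dakin-type oxidation: Baeyer–Villiger migration of the electron-rich aryl group turns the aldehyde into the aryl formate, which methanolysis cleaves to the phenol.

Step 5
Reactants: 9 2,4-dimethoxy-6-(methoxymethoxy)phenol
Product: 10 2,4-dimethoxy-6-(methoxymethoxy)phenyl trifluoromethanesulfonate
Conditions: Tf2O, pyridine, CH2Cl2, −20 °C to 0 °C
Reagents that add atoms: trifluoromethanesulfonic anhydride, O=S(=O)(OS(=O)(=O)C(F)(F)F)C(F)(F)F
Why: O-Sulfonylation of the phenol; the pyridinium salt formed is too weak an acid to cleave the MOM acetal at this temperature.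

Step 6
Reactants: 5 (E)-4-methylpent-1-enylboronic acid B(mac) ester; 11 isopropyllithium; 10 2,4-dimethoxy-6-(methoxymethoxy)phenyl trifluoromethanesulfonate
Product: 13 [(3R,4R)-4-[2,4-dimethoxy-6-(methoxymethoxy)phenyl]-2,6-dimethylheptan-3-yl]boronic acid B(mac) ester, via lithium ate complex 12 (not isolated)
Conditions: 5, iPrLi (pentane), THF, −78 °C to rt; then 10, Pd(OAc)2 (cat.), MandyPhos ligand [1,1′-bis(bis(3,5-dimethylphenyl)phosphino)-2,2′-bis(α-(dimethylamino)benzyl)ferrocene, one enantiomer] (cat.), THF, 40 °C
Reagents that add atoms: none
Why: Isopropyllithium adds to the boron of 5 to give the four-coordinate ate complex 12. Oxidative addition of the zerovalent palladium–bisphosphine into triflate 10 gives a cationic arylpalladium species (divalent palladium, non-coordinating triflate) that binds the alkene of 12. The metal-induced 1,2-metallate shift then moves isopropyl from boron to C3 anti-periplanar to the palladium that bonds to C4, and reductive elimination with retention forms C4–C4a; the closest known reaction is the palladium/MandyPhos conjunctive cross-coupling of β-alkyl alkenyl B(mac) ate complexes with aryl triflates. No ring is closed. The relative configuration of C3 and C4 follows from the stereospecific anti addition across the (E)-alkene, and the absolute configuration from the alkene face that the chiral ligand lets palladium bind. The step needs the metallate shift to outrun direct alkenyl transfer to palladium (Suzuki–Miyaura coupling); the hindered diol on boron, the triflate leaving group and halide-free isopropyllithium are chosen for this. Only isopropyl can migrate, because it is the sole carbon ligand on boron besides the activated alkene.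

Step 7
Reactants: 13 [(3R,4R)-4-[2,4-dimethoxy-6-(methoxymethoxy)phenyl]-2,6-dimethylheptan-3-yl]boronic acid B(mac) ester
Product: 15 (2R,3R)-3-[2,4-dimethoxy-6-(methoxymethoxy)phenyl]-5-methyl-2-(propan-2-yl)hexanal, via α-chloro boronate 14 (not isolated)
Conditions: CH2Cl2, n-BuLi, THF, −100 °C; 13; ZnCl2, −100 °C to rt; then H2O2, aq. NaHCO3, THF, 0 °C
Reagents that add atoms: dichloromethane, ClCCl; hydrogen peroxide, OO
Why: Matteson homologation: LiCHCl2 adds to boron and C3 migrates to the carbenoid carbon with retention, displacing chloride; oxidation of the α-chloro boronate gives an α-chloro alcohol that collapses to the aldehyde. The near-neutral oxidation is chosen so that C3, now α to the carbonyl, does not epimerise.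

Step 8
Reactants: 15 (2R,3R)-3-[2,4-dimethoxy-6-(methoxymethoxy)phenyl]-5-methyl-2-(propan-2-yl)hexanal
Product: 16 (3R,4R)-2,5,7-trimethoxy-4-(2-methylpropyl)-3-(propan-2-yl)-3,4-dihydro-2H-chromene (both C2 epimers)
Conditions: conc. HCl (cat.), MeOH, 40 °C
Reagents that add atoms: methanol, CO
Why: Acid-catalysed acetal exchange: the MOM group passes to methanol as dimethoxymethane, and the freed phenol and the aldehyde close to the six-membered cyclic methyl acetal; the C2 mixture is irrelevant because C2 is ionised in step 9.

Step 9
Reactants: 16 (3R,4R)-2,5,7-trimethoxy-4-(2-methylpropyl)-3-(propan-2-yl)-3,4-dihydro-2H-chromene; 17 1,3,5-trimethoxybenzene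
Product: 18 (2R,3R,4R)-5,7-dimethoxy-4-(2-methylpropyl)-3-(propan-2-yl)-2-(2,4,6-trimethoxyphenyl)-3,4-dihydro-2H-chromene
Conditions: 17 (excess), BF3·OEt2 (cat.), CH2Cl2, −40 °C to 0 °C
Reagents that add atoms: none
Why: Friedel–Crafts arylation of an oxocarbenium ion: BF3 ionises the acetal and the arene attacks C2 from the face opposite the adjacent C3 isopropyl group, which should give the 2,3-trans (2R) product. Excess 17 and low temperature are meant to suppress alkylation by ring A and loss of the C3 proton.

Step 10
Reactants: 18 (2R,3R,4R)-5,7-dimethoxy-4-(2-methylpropyl)-3-(propan-2-yl)-2-(2,4,6-trimethoxyphenyl)-3,4-dihydro-2H-chromene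
Product: 19 (2R,3R,4R)-2-(3,5-diformyl-2,4,6-trimethoxyphenyl)-5,7-dimethoxy-4-(2-methylpropyl)-3-(propan-2-yl)-3,4-dihydro-2H-chromene-6,8-dicarbaldehyde
Conditions: Cl2CHOMe (excess), TiCl4 (excess), CH2Cl2, −20 °C to rt; then aq. HCl
Reagents that add atoms: dichloromethyl methyl ether, COC(Cl)Cl; water, O
Why: Rieche formylation: the TiCl4-activated dichloromethyl ether substitutes the four remaining ring positions (C6, C8, C3′, C5′), each activated by two ortho and one para oxygen substituent; the α-chloro ethers hydrolyse to aldehydes at work-up.

Step 11
Reactants: 19 (2R,3R,4R)-2-(3,5-diformyl-2,4,6-trimethoxyphenyl)-5,7-dimethoxy-4-(2-methylpropyl)-3-(propan-2-yl)-3,4-dihydro-2H-chromene-6,8-dicarbaldehyde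
Product: 20 sideroxylonal C, (2R,3R,4R)-2-(3,5-diformyl-2,4,6-trihydroxyphenyl)-5,7-dihydroxy-4-(2-methylpropyl)-3-(propan-2-yl)-3,4-dihydro-2H-chromene-6,8-dicarbaldehyde
Conditions: BCl3 (excess), CH2Cl2, −78 °C to rt; then H2O
Reagents that add atoms: none
Why: Lewis-acid demethylation: each of the five methoxy groups lies ortho to a formyl group, so BCl3 is delivered by chelation and cleaves them as chloromethane under conditions that should leave the aldehydes and the pyran ring intact; hydrolysis frees the phenols.

## Compound list

1 | acenaphthylene-1,2-dione (acenaphthoquinone) | O=C1C(=O)c2cccc3cccc1c23 | starting material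
2 | (1R,2S)-1,2-dimethyl-1,2-dihydroacenaphthylene-1,2-diol (cis, meso) | C[C@]1(O)c2cccc3cccc(c23)[C@@]1(C)O | intermediate
3 | 4-methylpent-1-yne | CC(C)CC#C | starting material
4 | 2-[(E)-4-methylpent-1-enyl]-1,3,2-benzodioxaborole | CC(C)C/C=C/B1Oc2ccccc2O1 | intermediate (not isolated)
5 | (E)-4-methylpent-1-enylboronic acid B(mac) ester (cyclic boronate of diol 2, cis-fused) | CC(C)C/C=C/B1O[C@]2(C)c3cccc4cccc(c34)[C@]2(C)O1 | intermediate
6 | 2-hydroxy-4,6-dimethoxybenzaldehyde | COc1cc(O)c(C=O)c(OC)c1 | starting material
7 | 2,4-dimethoxy-6-(methoxymethoxy)benzaldehyde | COCOc1cc(OC)cc(OC)c1C=O | intermediate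
8 | 2,4-dimethoxy-6-(methoxymethoxy)phenyl formate | COCOc1cc(OC)cc(OC)c1OC=O | intermediate (not isolated)
9 | 2,4-dimethoxy-6-(methoxymethoxy)phenol | COCOc1cc(OC)cc(OC)c1O | intermediate
10 | 2,4-dimethoxy-6-(methoxymethoxy)phenyl trifluoromethanesulfonate | COCOc1cc(OC)cc(OC)c1OS(=O)(=O)C(F)(F)F | intermediate
11 | isopropyllithium | [Li]C(C)C | starting material
12 | lithium isopropyl[(E)-4-methylpent-1-enyl]borate of diol 2 (ate complex, configuration at boron not defined) | [Li+].CC(C)C/C=C/[B-]1(C(C)C)O[C@]2(C)c3cccc4cccc(c34)[C@]2(C)O1 | intermediate (not isolated)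
13 | [(3R,4R)-4-[2,4-dimethoxy-6-(methoxymethoxy)phenyl]-2,6-dimethylheptan-3-yl]boronic acid B(mac) ester | CC(C)C[C@H]([C@H](B1O[C@]2(C)c3cccc4cccc(c34)[C@]2(C)O1)C(C)C)c1c(OC)cc(OC)cc1OCOC | intermediate
14 | [(2R,3R)-1-chloro-3-[2,4-dimethoxy-6-(methoxymethoxy)phenyl]-5-methyl-2-(propan-2-yl)hexyl]boronic acid B(mac) ester (both C1 epimers) | CC(C)C[C@H]([C@H](C(Cl)B1O[C@]2(C)c3cccc4cccc(c34)[C@]2(C)O1)C(C)C)c1c(OC)cc(OC)cc1OCOC | intermediate (not isolated)
15 | (2R,3R)-3-[2,4-dimethoxy-6-(methoxymethoxy)phenyl]-5-methyl-2-(propan-2-yl)hexanal | CC(C)C[C@H]([C@H](C=O)C(C)C)c1c(OC)cc(OC)cc1OCOC | intermediate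
16 | (3R,4R)-2,5,7-trimethoxy-4-(2-methylpropyl)-3-(propan-2-yl)-3,4-dihydro-2H-chromene (both C2 epimers) | CC(C)C[C@H]1c2c(OC)cc(OC)cc2OC(OC)[C@@H]1C(C)C | intermediate
17 | 1,3,5-trimethoxybenzene | COc1cc(OC)cc(OC)c1 | starting material
18 | (2R,3R,4R)-5,7-dimethoxy-4-(2-methylpropyl)-3-(propan-2-yl)-2-(2,4,6-trimethoxyphenyl)-3,4-dihydro-2H-chromene | CC(C)C[C@H]1c2c(OC)cc(OC)cc2O[C@@H](c2c(OC)cc(OC)cc2OC)[C@@H]1C(C)C | intermediate
19 | (2R,3R,4R)-2-(3,5-diformyl-2,4,6-trimethoxyphenyl)-5,7-dimethoxy-4-(2-methylpropyl)-3-(propan-2-yl)-3,4-dihydro-2H-chromene-6,8-dicarbaldehyde | CC(C)C[C@H]1c2c(OC)c(C=O)c(OC)c(C=O)c2O[C@@H](c2c(OC)c(C=O)c(OC)c(C=O)c2OC)[C@@H]1C(C)C | intermediate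
20 | sideroxylonal C, (2R,3R,4R)-2-(3,5-diformyl-2,4,6-trihydroxyphenyl)-5,7-dihydroxy-4-(2-methylpropyl)-3-(propan-2-yl)-3,4-dihydro-2H-chromene-6,8-dicarbaldehyde | CC(C)C[C@H]1c2c(O)c(C=O)c(O)c(C=O)c2O[C@@H](c2c(O)c(C=O)c(O)c(C=O)c2O)[C@@H]1C(C)C | target

## Step count and risks

Total step count: 11. Longest linear sequence: 9 steps (steps 3 to 11, from 6 to 20).

**Step 6 (key step).** The most likely failure is direct transfer of the alkenyl group from boron to palladium (the Suzuki–Miyaura pathway) outrunning the metallate shift, because a secondary alkyl group migrates slowly and the di-ortho-substituted aryl group crowds the alkene-bound palladium. Oxidative addition into the electron-rich, hindered triflate may also be slow, and β-hydride elimination from the C4–palladium intermediate or erosion of enantioselectivity is possible.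

Fallback, from 10 back to the route at 15:
- Miyaura borylation of 10 (B2pin2, KOAc, Pd(OAc)2 with 2-dicyclohexylphosphino-2′,6′-dimethoxybiphenyl) would give 2-[2,4-dimethoxy-6-(methoxymethoxy)phenyl]-4,4,5,5-tetramethyl-1,3,2-dioxaborolane F1.
- Lithiation–borylation with the carbenoid from 3-methylbutyl 2,4,6-triisopropylbenzoate F2 (s-BuLi and the appropriate enantiomer of sparteine, −78 °C; then F1 and warming) would move the aryl group from boron to carbon. It would give 2-[(1S)-1-[2,4-dimethoxy-6-(methoxymethoxy)phenyl]-3-methylbutyl]-4,4,5,5-tetramethyl-1,3,2-dioxaborolane F3, with C4 set by the diamine.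
- A second homologation with the carbenoid from 2-methylpropyl 2,4,6-triisopropylbenzoate F4 would give the pinacol ester of [(3R,4R)-4-[2,4-dimethoxy-6-(methoxymethoxy)phenyl]-2,6-dimethylheptan-3-yl]boronic acid F5. C4 is retained in the migration and C3 is set by the diamine.
- F5 would be taken through the conditions of step 7, via its α-chloro homologue, the pinacol ester of [(2R,3R)-1-chloro-3-[2,4-dimethoxy-6-(methoxymethoxy)phenyl]-5-methyl-2-(propan-2-yl)hexyl]boronic acid F6, to aldehyde 15.

**Step 7.** The hindered secondary boronate may fail to hold the carbenoid long enough for migration, oxygen rather than carbon may migrate, and C3 may epimerise once it is α to the aldehyde during oxidative work-up.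

Fallback, from 13 back to the route at 15: Zweifel olefination of 13 (vinyllithium, then I2 and NaOMe) would replace boron by a vinyl group with retention and give (3S,4R)-4-[2,4-dimethoxy-6-(methoxymethoxy)phenyl]-6-methyl-3-(propan-2-yl)hept-1-ene F7. Lemieux–Johnson cleavage (OsO4 cat., NaIO4) would then give 15 under neutral conditions.

**Step 9.** Attack of the arene on the wrong face of the oxocarbenium ion, loss of the C3 proton from that ion (epimerisation through the enol ether), alkylation by ring A of a second molecule, and acid-induced reopening of O1–C2 in the product are the likely failure processes.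

Fallback, from 15 back to the route at 18: 2,4,6-trimethoxyphenyllithium (from 17 and n-BuLi) would add to aldehyde 15 at low temperature and give (2R,3R)-3-[2,4-dimethoxy-6-(methoxymethoxy)phenyl]-5-methyl-2-(propan-2-yl)-1-(2,4,6-trimethoxyphenyl)hexan-1-ol F8 as a mixture at the carbinol carbon. Catalytic HCl in methanol would then remove the MOM group and ionise the benzylic alcohol, and the phenol would capture the cation to close O1–C2 and give 18. Here C2–aryl is formed under basic conditions and only the ring closure needs acid.

**Step 10.** Substitution may stop short of four formyl groups because each first formyl group deactivates its ring. TiCl4 may ionise O1–C2 and scramble C2 or C3 through the ring-opened cation. Ipso attack at C1′ may cleave ring B from C2.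

Fallback, from 18 to the target 20: BBr3 would first cleave all five methyl ethers to (2R,3R,4R)-4-(2-methylpropyl)-3-(propan-2-yl)-2-(2,4,6-trihydroxyphenyl)-3,4-dihydro-2H-chromene-5,7-diol F9. Vilsmeier–Haack formylation of the free phloroglucinol rings (POCl3, DMF, then aqueous hydrolysis), the standard way to diformylate phloroglucinols, would then give 20 directly.

## Further compounds

F1 | step 6 | 2-[2,4-dimethoxy-6-(methoxymethoxy)phenyl]-4,4,5,5-tetramethyl-1,3,2-dioxaborolane | COCOc1cc(OC)cc(OC)c1B1OC(C)(C)C(C)(C)O1
F2 | step 6 | 3-methylbutyl 2,4,6-triisopropylbenzoate | CC(C)CCOC(=O)c1c(C(C)C)cc(C(C)C)cc1C(C)C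
F3 | step 6 | 2-[(1S)-1-[2,4-dimethoxy-6-(methoxymethoxy)phenyl]-3-methylbutyl]-4,4,5,5-tetramethyl-1,3,2-dioxaborolane | CC(C)C[C@H](B1OC(C)(C)C(C)(C)O1)c1c(OC)cc(OC)cc1OCOC
F4 | step 6 | 2-methylpropyl 2,4,6-triisopropylbenzoate | CC(C)COC(=O)c1c(C(C)C)cc(C(C)C)cc1C(C)C
F5 | step 6 | [(3R,4R)-4-[2,4-dimethoxy-6-(methoxymethoxy)phenyl]-2,6-dimethylheptan-3-yl]boronic acid pinacol ester | CC(C)C[C@H]([C@H](B1OC(C)(C)C(C)(C)O1)C(C)C)c1c(OC)cc(OC)cc1OCOC
F6 | step 6 | [(2R,3R)-1-chloro-3-[2,4-dimethoxy-6-(methoxymethoxy)phenyl]-5-methyl-2-(propan-2-yl)hexyl]boronic acid pinacol ester (both C1 epimers) | CC(C)C[C@H]([C@H](C(Cl)B1OC(C)(C)C(C)(C)O1)C(C)C)c1c(OC)cc(OC)cc1OCOC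
F7 | step 7 | (3S,4R)-4-[2,4-dimethoxy-6-(methoxymethoxy)phenyl]-6-methyl-3-(propan-2-yl)hept-1-ene | CC(C)C[C@H]([C@H](C=C)C(C)C)c1c(OC)cc(OC)cc1OCOC
F8 | step 9 | (2R,3R)-3-[2,4-dimethoxy-6-(methoxymethoxy)phenyl]-5-methyl-2-(propan-2-yl)-1-(2,4,6-trimethoxyphenyl)hexan-1-ol (both C1 epimers) | CC(C)C[C@H]([C@H](C(O)c1c(OC)cc(OC)cc1OC)C(C)C)c1c(OC)cc(OC)cc1OCOC
F9 | step 10 | (2R,3R,4R)-4-(2-methylpropyl)-3-(propan-2-yl)-2-(2,4,6-trihydroxyphenyl)-3,4-dihydro-2H-chromene-5,7-diol | CC(C)C[C@H]1c2c(O)cc(O)cc2O[C@@H](c2c(O)cc(O)cc2O)[C@@H]1C(C)C
A1 | alternative 1 | sideroxylonal C pentamethyl ether, (2R,3R,4R), identical with 19 | CC(C)C[C@H]1c2c(OC)c(C=O)c(OC)c(C=O)c2O[C@@H](c2c(OC)c(C=O)c(OC)c(C=O)c2OC)[C@@H]1C(C)C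
A2 | alternative 1 | 1,3-bis(3,5-diformyl-2,4,6-trimethoxyphenyl)-5-methyl-2-(propan-2-yl)hexan-1-ol, with C1, C2 and C3 configured as C2, C3 and C4 of the target | CC(C)C[C@@H](c1c(OC)c(C=O)c(OC)c(C=O)c1OC)[C@@H](C(C)C)[C@@H](O)c1c(OC)c(C=O)c(OC)c(C=O)c1OC
A3 | alternative 2 | (2R,3R,4R)-3-(2-chloropropan-2-yl)-5,7-dimethoxy-4-(2-methylpropyl)-2-(2,4,6-trimethoxyphenyl)-3,4-dihydro-2H-chromene | CC(C)C[C@H]1c2c(OC)cc(OC)cc2O[C@@H](c2c(OC)cc(OC)cc2OC)[C@@H]1C(C)(C)Cl
A4 | alternative 2 | tert-butyl{2-[(4R)-2,6-dimethylhept-2-en-4-yl]-3,5-dimethoxyphenoxy}dimethylsilane | CC(C)C[C@H](C=C(C)C)c1c(OC)cc(OC)cc1O[Si](C)(C)C(C)(C)C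
A5 | alternative 2 | 2,4,6-trimethoxybenzaldehyde | COc1cc(OC)c(C=O)c(OC)c1
A6 | alternative 3 | methyl 2-[(2R,3R,4R)-5,7-dimethoxy-3-(propan-2-yl)-2-(2,4,6-trimethoxyphenyl)-3,4-dihydro-2H-chromen-4-yl]acetate | COC(=O)C[C@H]1c2c(OC)cc(OC)cc2O[C@@H](c2c(OC)cc(OC)cc2OC)[C@@H]1C(C)C
A7 | alternative 3 | methyl (2E,4R,5R)-5-hydroxy-4-(propan-2-yl)-5-(2,4,6-trimethoxyphenyl)pent-2-enoate | COC(=O)/C=C/[C@@H](C(C)C)[C@@H](O)c1c(OC)cc(OC)cc1OC
A8 | alternative 3 | 3,5-dimethoxy-2-(trimethylsilyl)phenyl trifluoromethanesulfonate | COc1cc(OC)c([Si](C)(C)C)c(OS(=O)(=O)C(F)(F)F)c1
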